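The data were generated by integration for substances that don't exist; noise was put on by code.

As the chemist on this enzyme flask, I had its own readings so far (the south-east run) and one earlier run at 22 °C (the north-east run), and I had to choose at 3.0 min what to do next.

all flasks: starting material 0.20 mM; free enzyme 0.048 µM

| charge | protic impurity | temperature | remark | time |
|---|---|---|---|---|
| south-east | 0.020 mM | 37 °C | the very flask that is asked about, followed so far |  |
| north-east | 0.020 mM | 22 °C | run made earlier |  |
| flask | 0.0200 mM | 37 °C |  | 3.0 min |

- target taken out counts as made
- the numbers in the tables scatter by 2 percentage points (one standard deviation)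
- additions bring no volume worth counting

- elm: at 3.0 min raise the temperature by 20 K, then wait 1.5 min
- ash: at 3.0 min take out 90% of the target then present, then wait 1.5 min
- alder: change nothing and wait 1.5 min more
- cedar: at 3.0 min add free enzyme, 50.0% of the amount charged, then wait 1.5 min

- target, in percent of the starting material first charged, at 3.0 min
- the option that brings most further target ("none" if no option brings more than 2 percentage points) (elm / ash / alder / cedar / none)
- target present, with what was taken out counted in, in percent of the starting material first charged, after ash
- target present, with what was taken out counted in, in percent of the starting material first charged, after cedar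

| run | time / min | target / % | starting material / % |
|---|---|---|---|
| south-east | 0.200 | 57 | 36 |
| south-east | 0.333 | 63 | 23 |
| south-east | 0.500 | 63 | 24 |
| south-east | 0.833 | 61 | 18 |
| south-east | 1.33 | 52 | 18 |
| south-east | 2.50 | 40 | 11 |
| north-east | 0.417 | 69 | 21 |
| north-east | 0.667 | 79 | 16 |
| north-east | 1.00 | 71 | 3 |
| north-east | 2.00 | 52 | 3 |
| north-east | 3.00 | 36 | 3 |
| north-east | 5.00 | 27 | 3 |

(scatter of a reading: 2 percentage points)

I followed one molecule that was either starting material or target, and called these two forms the pool. Reading the south-east table from 0.833 min on, the target fell from 61% to 40%, and the starting material fell with it, from 18% to 11%. So I took the target share of the pool, c(target)/(c(target) + c(starting material)), as the quantity to carry: my molecule's chance of standing on target at a given moment. Those rows gave the target share 76.5%, a reading with the scatter of the table. In those rows the pool read 79.0% and then 51.0%, which I read as a pseudo-first-order loss of 0.263 min⁻¹.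

Carried on to 3.0 min, this loss gave me an estimated pool of 44.7%, so I expected 34.2% target. For waiting I estimated 23.1%, less than my figure for 3.0 min. With ash, I counted 30.8% as taken out and assumed that the rest of the pool refilled the target at the same share, which gave 38.0%. That is an estimated gain of 3.8 percentage points, above the margin. The last three north-east rows gave a higher share at 22 °C, a reading of 92.7%, so I expected elm to lower the share. The share looked steady within the scatter of those south-east rows, so I booked no gain for cedar. My choice was ash.

The forecast gave 36% now, none as best, 35% after ash and 31% after cedar, holding that the target “is not in equilibrium with starting material”. There my reading differed.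

The flask gave 37.9% target; the best option was ash, bringing 6.1 points, with 44.0% after ash and 23.7% after cedar.

    free enzyme → unfolded enzyme (k = 4.50 × 10⁻⁴ s⁻¹, Ea = 261 kJ mol⁻¹)
    starting material + free enzyme ⇌ complex (K = 14000 L mol⁻¹, k = 3.90 × 10⁶ L mol⁻¹ s⁻¹, Ea = 15.0 kJ mol⁻¹, ΔH = −5.00 kJ mol⁻¹)
    complex ⇌ free enzyme + target (K = 2.50 × 10⁻⁴ M, k = 1500 s⁻¹, Ea = 57.0 kJ mol⁻¹, ΔH = −63.0 kJ mol⁻¹)
    free enzyme + target → free enzyme + over-reaction product (k = 1.30 × 10⁵ L mol⁻¹ s⁻¹, Ea = 16.0 kJ mol⁻¹)
    starting material + protic impurity → quenched substrate (k = 240 L mol⁻¹ s⁻¹, Ea = 40.0 kJ mol⁻¹)
    target ⇌ isomer of the product (K = 0.120, k = 0.00790 s⁻¹, Ea = 81.0 kJ mol⁻¹, ΔH = −32.0 kJ mol⁻¹)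
    (constants at 37 °C)

At 3.00 min this flask held target 37.9% beside starting material 11.0%, a pool of 48.9%, and my read share 76.5% of that pool comes to 37.4% target. Ash ended at 44.0%, above my 38.0%. The neighbouring flask had the same charges at 22 °C, and for that temperature the north-east rows had given me a read share of 92.7%. At 3.00 min the neighbouring flask had a pool of 46.6%, of which that share comes to 43.2% target, and it held 43.2%.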